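Everything rests on assembling ring A by a cyclobutenone–alkyne benzannulation rather than by decorating phloroglucinol. Ring A carries oxygen on C5, C7 and C8a, and the 4-hydroxybenzyl group on C8 sits between C7–O and C8a–O1; the key step exploits exactly this pattern. Heating 3-(benzyloxy)cyclobutenone with the ynol silyl ether TIPSO–C≡C–CH2Ar joins C7–C8, C4a–C8a and C6–C7 in one operation and releases O7 as free phenol, O1 as silyl ether and O5 as benzyl ether. O1 can then be bared alone, bonded to C2 of an enantiopure trans-glycidate with inversion, and ring C closed at C4a by acylation.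

Key step: step 4

Atom labels: flavonoid numbering (O1, C2, C3, C4, C4a, C5 to C8, C8a) is used for the target and for the atoms that become part of it.

Assumption: the lipase that resolves methyl trans-3-(4-methoxyphenyl)glycidate is taken to hydrolyse the (2S,3R)-antipode of the 4-benzyloxy analogue with the same preference.

Step 1
Reactants: 1 4-(benzyloxy)benzyl chloride; 2 ethynylmagnesium bromide
Product: 3 1-(benzyloxy)-4-(prop-2-yn-1-yl)benzene
Conditions: 2 (0.5 M in THF, 2.5 equiv), CuCl (10 mol%), THF, 60 °C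
Reagents that add atoms: none
Why: Copper-catalysed alkynylation of a benzylic halide with an alkynyl Grignard reagent (SN2-type cross-coupling) should give the skipped aryl alkyne, and the excess of acetylide keeps the product from being benzylated a second time.

Step 2
Reactants: 3 1-(benzyloxy)-4-(prop-2-yn-1-yl)benzene
Product: 6 3-[4-(benzyloxy)phenyl]-1-(triisopropylsilyloxy)prop-1-yne, via lithium acetylide 4 (not isolated), via lithium ynolate 5 (not isolated)
Conditions: n-BuLi (1.0 equiv), THF, −78 °C; t-BuOOLi (from t-BuOOH and LiHMDS), −78 to 0 °C; TIPSOTf, −78 to 0 °C; Et3N-deactivated silica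
Reagents that add atoms: tert-butyl hydroperoxide CC(C)(C)OO; triisopropylsilyl trifluoromethanesulfonate CC(C)[Si](OS(=O)(=O)C(F)(F)F)(C(C)C)C(C)C
Why: Oxidation of a lithium acetylide by lithium tert-butyl peroxide (electrophilic oxygen transfer to carbon) gives the ynolate, which the bulky silyl triflate traps on oxygen, and this entry avoids exposing an easily enolised arylacetic ester to the strong bases of an ester homologation.

Step 3
Reactants: 7 3-ethoxycyclobut-2-en-1-one
Product: 8 3-(benzyloxy)cyclobut-2-en-1-one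
Conditions: BnOH (3 equiv), PPTS (5 mol%), 5 Å MS, PhMe, 40 °C
Reagents that add atoms: benzyl alcohol OCc1ccccc1
Why: Acid-catalysed vinylogous transesterification, in which benzyl alcohol adds to C3 of the protonated enone and the mixed ketal expels ethanol that the sieves retain, while the temperature stays far below that of electrocyclic opening so the alcohol meets no ketene.

Step 4
Reactants: 8 3-(benzyloxy)cyclobut-2-en-1-one; 6 3-[4-(benzyloxy)phenyl]-1-(triisopropylsilyloxy)prop-1-yne
Product: 13 5-(benzyloxy)-2-[4-(benzyloxy)benzyl]-3-(triisopropylsilyloxy)phenol, via vinylketene 9 (not isolated), via vinylcyclobutenone 10 (not isolated), via dienylketene 11 (not isolated), via cyclohexadienone 12 (not isolated)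
Conditions: 8 added slowly to 6 (1.3 equiv) in PhMe at 110 °C (sealed vessel, Ar), then 110 °C until 10 is consumed
Reagents that add atoms: none
Why: Strain release drives conrotatory four-electron opening of 8 to vinylketene 9, whose ketene unit undergoes [2+2] cycloaddition with 6 to give 10; a second four-electron opening gives dienylketene 11, six-electron electrocyclisation gives dienone 12, and enolisation gives phenol 13. The closest known reaction type is the Danheiser benzannulation of cyclobutenones with trialkylsilyloxyalkynes. Ring A, the only ring closed, forms by thermal disrotatory six-electron electrocyclisation (C6–C7) after the cycloaddition has laid down C7–C8 and C4a–C8a. No stereocentre survives, since the sp3 carbon of 10 becomes aromatic C4a. The one selectivity needed is the orientation of the ketene–alkyne union, and the polarisation of the ynol ether secures it: the benzyl-bearing carbon remote from oxygen is nucleophilic and bonds to the electrophilic ketene carbonyl carbon (future C7), which places the benzyl group between the new OH and the OTIPS group. Slow addition of 8 to excess 6 keeps the ketene dilute, which should limit its dimerisation and its capture by the product phenol.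

Step 5
Reactants: 13 5-(benzyloxy)-2-[4-(benzyloxy)benzyl]-3-(triisopropylsilyloxy)phenol
Product: 14 {3,5-bis(benzyloxy)-2-[4-(benzyloxy)benzyl]phenoxy}triisopropylsilane
Conditions: BnBr (1.2 equiv), K2CO3, dry acetone, 50 °C
Reagents that add atoms: benzyl bromide BrCc1ccccc1
Why: Williamson etherification of the only free phenol (O7) with a mild carbonate base in dry acetone, conditions under which the hindered aryl triisopropylsilyl ether on O1 should persist.

Step 6
Reactants: 14 {3,5-bis(benzyloxy)-2-[4-(benzyloxy)benzyl]phenoxy}triisopropylsilane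
Product: 15 3,5-bis(benzyloxy)-2-[4-(benzyloxy)benzyl]phenol
Conditions: TBAF, AcOH (1:1), THF, 0 °C
Reagents that add atoms: none
Why: Fluoride-induced desilylation driven by the strong Si–F bond frees O1 alone, and the acetic acid buffer protonates the electron-rich phenoxide as it forms.

Step 7
Reactants: 16 4-(benzyloxy)benzaldehyde; 17 methyl chloroacetate
Product: 18 methyl rac-trans-3-[4-(benzyloxy)phenyl]oxirane-2-carboxylate
Conditions: NaOMe, MeOH, −10 °C to rt; poured into ice water, crystallised
Reagents that add atoms: none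
Why: Darzens glycidic ester condensation, in which the chloroacetate enolate adds to the aldehyde and the halohydrin alkoxide displaces chloride, should favour the trans-epoxide, which crystallises as the racemate.

Step 8
Reactants: 18 methyl rac-trans-3-[4-(benzyloxy)phenyl]oxirane-2-carboxylate
Product: 19 methyl (2R,3S)-3-[4-(benzyloxy)phenyl]oxirane-2-carboxylate
Conditions: lipase from Serratia marcescens, PhMe / phosphate buffer (pH 8), 30 °C, stopped just past half conversion; basic wash, crystallisation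
Reagents that add atoms: none
Why: Lipase-catalysed kinetic resolution by enantioselective ester hydrolysis removes the (2S,3R)-antipode into the aqueous phase and leaves the (2R,3S)-ester, which fixes the absolute configuration of the carbon that becomes C3 (kept) and of the carbon that becomes C2 (inverted in step 9).

Step 9
Reactants: 15 3,5-bis(benzyloxy)-2-[4-(benzyloxy)benzyl]phenol; 19 methyl (2R,3S)-3-[4-(benzyloxy)phenyl]oxirane-2-carboxylate
Product: 20 methyl (2R,3R)-3-{3,5-bis(benzyloxy)-2-[4-(benzyloxy)benzyl]phenoxy}-3-[4-(benzyloxy)phenyl]-2-hydroxypropanoate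
Conditions: 19 (1.2 equiv), Cs2CO3 (0.2 equiv), DMF, 60 °C
Reagents that add atoms: none
Why: Base-catalysed SN2 opening of an aryl epoxide by a phenoxide occurs at the benzylic carbon anti to the C–O bond, so that carbon inverts from S to R (future C2) while the carbinol carbon keeps its R configuration (future C3), and the basic aprotic medium suppresses ionisation to a 4-alkoxybenzyl cation.

Step 10
Reactants: 20 methyl (2R,3R)-3-{3,5-bis(benzyloxy)-2-[4-(benzyloxy)benzyl]phenoxy}-3-[4-(benzyloxy)phenyl]-2-hydroxypropanoate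
Product: 21 (2R,3R)-3-{3,5-bis(benzyloxy)-2-[4-(benzyloxy)benzyl]phenoxy}-3-[4-(benzyloxy)phenyl]-2-hydroxypropanoic acid
Conditions: LiOH, THF–H2O, 0 °C; then 1 M HCl to pH 3, 0 °C
Reagents that add atoms: lithium hydroxide [Li+].[OH-]
Why: Saponification of the methyl ester by acyl–oxygen cleavage at low temperature leaves both stereocentres alone, because the neighbouring hydroxyl is ionised first and disfavours removal of the alpha proton.

Step 11
Reactants: 21 (2R,3R)-3-{3,5-bis(benzyloxy)-2-[4-(benzyloxy)benzyl]phenoxy}-3-[4-(benzyloxy)phenyl]-2-hydroxypropanoic acid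
Product: 24 (2R,3R)-5,7-bis(benzyloxy)-8-[4-(benzyloxy)benzyl]-2-[4-(benzyloxy)phenyl]-3-hydroxychroman-4-one, via mixed anhydride 22 (not isolated), via 3-O-trifluoroacetate 23 (not isolated)
Conditions: (CF3CO)2O (3 equiv), CH2Cl2, 0 °C to rt; evaporate; MeOH, rt
Reagents that add atoms: none
Why: Intramolecular Friedel–Crafts acylation through the mixed trifluoroacetic anhydride closes C4–C4a on the very electron-rich ring A at the only position the O1 tether can reach (C8 is blocked), the hydroxyl being masked in the flask as a trifluoroacetate that methanol removes, and no bond to C2 or C3 is broken.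

Step 12
Reactants: 24 (2R,3R)-5,7-bis(benzyloxy)-8-[4-(benzyloxy)benzyl]-2-[4-(benzyloxy)phenyl]-3-hydroxychroman-4-one
Product: 25 (2R,3R)-3,5,7-trihydroxy-8-(4-hydroxybenzyl)-2-(4-hydroxyphenyl)chroman-4-one (CNP0153057.1)
Conditions: H2 (1 atm), 10% Pd/C, EtOAc–MeOH, rt, stopped after uptake of four equivalents
Reagents that add atoms: none
Why: Catalytic hydrogenolysis cleaves the four aryl benzyl ethers under neutral conditions faster than it touches the diarylmethane C8–CH2 bond, the cyclic C2–O1 bond or the C4 ketone, so the trans (2R,3R) pair should be carried through unchanged.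

Compound list
1 | 4-(benzyloxy)benzyl chloride | ClCc1ccc(OCc2ccccc2)cc1 | starting material
2 | ethynylmagnesium bromide | C#C[Mg]Br | starting material
3 | 1-(benzyloxy)-4-(prop-2-yn-1-yl)benzene | C#CCc1ccc(OCc2ccccc2)cc1 | intermediate
4 | lithium 3-[4-(benzyloxy)phenyl]prop-1-yn-1-ide (lithium acetylide) | [Li]C#CCc1ccc(OCc2ccccc2)cc1 | intermediate
5 | lithium 3-[4-(benzyloxy)phenyl]prop-1-yn-1-olate (lithium ynolate) | [Li+].[O-]C#CCc1ccc(OCc2ccccc2)cc1 | intermediate
6 | 3-[4-(benzyloxy)phenyl]-1-(triisopropylsilyloxy)prop-1-yne | CC(C)[Si](OC#CCc1ccc(OCc2ccccc2)cc1)(C(C)C)C(C)C | intermediate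
7 | 3-ethoxycyclobut-2-en-1-one | CCOC1=CC(=O)C1 | starting material
8 | 3-(benzyloxy)cyclobut-2-en-1-one | O=C1C=C(OCc2ccccc2)C1 | intermediate
9 | 3-(benzyloxy)buta-1,3-dien-1-one (vinylketene) | C=C(OCc1ccccc1)C=C=O | intermediate
10 | 4-[1-(benzyloxy)ethenyl]-2-[4-(benzyloxy)benzyl]-3-(triisopropylsilyloxy)cyclobut-2-en-1-one (racemic at C4) | O=C1C(Cc2ccc(OCc3ccccc3)cc2)=C(O[Si](C(C)C)(C(C)C)C(C)C)C1C(=C)OCc1ccccc1 | intermediate
11 | (3E)-5-(benzyloxy)-2-[4-(benzyloxy)benzyl]-3-(triisopropylsilyloxy)hexa-1,3,5-trien-1-one (ketene carbon chain and vinyl group cis) | O=C=C(Cc1ccc(OCc2ccccc2)cc1)/C(O[Si](C(C)C)(C(C)C)C(C)C)=C\C(=C)OCc1ccccc1 | intermediate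
12 | 5-(benzyloxy)-2-[4-(benzyloxy)benzyl]-3-(triisopropylsilyloxy)cyclohexa-2,4-dien-1-one | O=C1CC(OCc2ccccc2)=CC(O[Si](C(C)C)(C(C)C)C(C)C)=C1Cc1ccc(OCc2ccccc2)cc1 | intermediate
13 | 5-(benzyloxy)-2-[4-(benzyloxy)benzyl]-3-(triisopropylsilyloxy)phenol | Oc1cc(OCc2ccccc2)cc(O[Si](C(C)C)(C(C)C)C(C)C)c1Cc1ccc(OCc2ccccc2)cc1 | intermediate
14 | {3,5-bis(benzyloxy)-2-[4-(benzyloxy)benzyl]phenoxy}triisopropylsilane | CC(C)[Si](Oc1cc(OCc2ccccc2)cc(OCc2ccccc2)c1Cc1ccc(OCc2ccccc2)cc1)(C(C)C)C(C)C | intermediate
15 | 3,5-bis(benzyloxy)-2-[4-(benzyloxy)benzyl]phenol | Oc1cc(OCc2ccccc2)cc(OCc2ccccc2)c1Cc1ccc(OCc2ccccc2)cc1 | intermediate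
16 | 4-(benzyloxy)benzaldehyde | O=Cc1ccc(OCc2ccccc2)cc1 | starting material
17 | methyl chloroacetate | COC(=O)CCl | starting material
18 | methyl rac-trans-3-[4-(benzyloxy)phenyl]oxirane-2-carboxylate (both enantiomers) | COC(=O)[C@@H]1O[C@H]1c1ccc(OCc2ccccc2)cc1.COC(=O)[C@H]1O[C@@H]1c1ccc(OCc2ccccc2)cc1 | intermediate
19 | methyl (2R,3S)-3-[4-(benzyloxy)phenyl]oxirane-2-carboxylate | COC(=O)[C@@H]1O[C@H]1c1ccc(OCc2ccccc2)cc1 | intermediate
20 | methyl (2R,3R)-3-{3,5-bis(benzyloxy)-2-[4-(benzyloxy)benzyl]phenoxy}-3-[4-(benzyloxy)phenyl]-2-hydroxypropanoate | COC(=O)[C@H](O)[C@H](Oc1cc(OCc2ccccc2)cc(OCc2ccccc2)c1Cc1ccc(OCc2ccccc2)cc1)c1ccc(OCc2ccccc2)cc1 | intermediate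
21 | (2R,3R)-3-{3,5-bis(benzyloxy)-2-[4-(benzyloxy)benzyl]phenoxy}-3-[4-(benzyloxy)phenyl]-2-hydroxypropanoic acid | OC(=O)[C@H](O)[C@H](Oc1cc(OCc2ccccc2)cc(OCc2ccccc2)c1Cc1ccc(OCc2ccccc2)cc1)c1ccc(OCc2ccccc2)cc1 | intermediate
22 | trifluoroacetic (2R,3R)-3-{3,5-bis(benzyloxy)-2-[4-(benzyloxy)benzyl]phenoxy}-3-[4-(benzyloxy)phenyl]-2-(trifluoroacetoxy)propanoic anhydride | O=C(OC(=O)C(F)(F)F)[C@H](OC(=O)C(F)(F)F)[C@H](Oc1cc(OCc2ccccc2)cc(OCc2ccccc2)c1Cc1ccc(OCc2ccccc2)cc1)c1ccc(OCc2ccccc2)cc1 | intermediate
23 | (2R,3R)-5,7-bis(benzyloxy)-8-[4-(benzyloxy)benzyl]-2-[4-(benzyloxy)phenyl]-4-oxochroman-3-yl trifluoroacetate | O=C1c2c(OCc3ccccc3)cc(OCc3ccccc3)c(Cc3ccc(OCc4ccccc4)cc3)c2O[C@H](c2ccc(OCc3ccccc3)cc2)[C@H]1OC(=O)C(F)(F)F | intermediate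
24 | (2R,3R)-5,7-bis(benzyloxy)-8-[4-(benzyloxy)benzyl]-2-[4-(benzyloxy)phenyl]-3-hydroxychroman-4-one | O=C1c2c(OCc3ccccc3)cc(OCc3ccccc3)c(Cc3ccc(OCc4ccccc4)cc3)c2O[C@H](c2ccc(OCc3ccccc3)cc2)[C@H]1O | intermediate
25 | (2R,3R)-3,5,7-trihydroxy-8-(4-hydroxybenzyl)-2-(4-hydroxyphenyl)chroman-4-one | O=C1c2c(O)cc(O)c(Cc3ccc(O)cc3)c2O[C@H](c2ccc(O)cc2)[C@H]1O | target

Total step count: 12. Longest linear sequence: 9 steps (steps 1, 2, 4, 5, 6, 9, 10, 11, 12).

Steps most likely to fail

Step 4. The vinylogous-ester stabilisation of the four-membered ring may slow its electrocyclic opening. Ketene dimerisation, acylation of the newly formed phenol by the ketene, or an oxygen-to-carbon silyl shift in the alkyne could then overtake the cycloaddition. In the fallback, ring A is taken from the aromatic pool instead of being built. Setting out from chloride 1, the sodium salt of commercial 3,5-bis(benzyloxy)phenol (NaH, toluene, 80 °C) is benzylated at its ortho carbon under tight ion-pair conditions, the classical ortho C-alkylation of phenoxides in non-polar media. Isomers from para or oxygen attack are separated. The route is rejoined at phenol 15, so steps 2 to 6 drop out, and no compound outside the list is made (entry F0).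

Step 9. The phenoxide may attack the ester carbonyl or the carbon next to it. Partial ionisation of the 4-alkoxybenzylic C–O bond may erode the inversion, and the ambident phenoxide may alkylate on carbon instead of oxygen. The fallback changes the electrophile from an epoxy ester to an epoxy alcohol, the substrate class on which benzylic opening by phenoxides in aqueous base is best established. Setting out from 19, NaBH4 (MeOH–THF, 0 °C) reduces the activated ester to [(2S,3S)-3-(4-(benzyloxy)phenyl)oxiran-2-yl]methanol F1. Phenol 15, as its sodium salt in aqueous dioxane at 70 °C, opens F1 at the benzylic carbon with inversion to give (2S,3R)-3-{3,5-bis(benzyloxy)-2-[4-(benzyloxy)benzyl]phenoxy}-3-[4-(benzyloxy)phenyl]propane-1,2-diol F2. Chemoselective oxidation of the primary alcohol (TEMPO, PhI(OAc)2, MeCN–H2O) then rejoins the route at acid 21.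

Step 11. Acid may heterolyse the benzylic aryl ether before the ring closes. The alpha-oxygenated acylium may lose carbon monoxide, or ring A may be trifluoroacetylated at C6. The fallback reverses the order of the two ring C bonds.
- Setting out from 15, Ac2O and BF3·OEt2 (CH2Cl2, 0 °C to rt) acetylate O1 and shift the acyl group by Fries rearrangement to the only free ortho carbon, giving 1-{4,6-bis(benzyloxy)-3-[4-(benzyloxy)benzyl]-2-hydroxyphenyl}ethan-1-one F3.
- MOMCl and iPr2NEt give 1-{4,6-bis(benzyloxy)-3-[4-(benzyloxy)benzyl]-2-(methoxymethoxy)phenyl}ethan-1-one F4.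
- Claisen–Schmidt condensation with 16 (KOH, EtOH) gives (E)-1-{4,6-bis(benzyloxy)-3-[4-(benzyloxy)benzyl]-2-(methoxymethoxy)phenyl}-3-[4-(benzyloxy)phenyl]prop-2-en-1-one F5.
- Juliá–Colonna epoxidation (poly-L-leucine, urea–H2O2, DBU, THF) gives {4,6-bis(benzyloxy)-3-[4-(benzyloxy)benzyl]-2-(methoxymethoxy)phenyl}{(2R,3S)-3-[4-(benzyloxy)phenyl]oxiran-2-yl}methanone F6.
- HCl in MeOH removes the acetal, and the freed O1 opens the epoxide at its benzylic carbon in 6-endo fashion with inversion. This rejoins the route at 24 and replaces steps 7 to 11.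

Further compounds
F0 | step 4 | none | none
F1 | step 9 | [(2S,3S)-3-(4-(benzyloxy)phenyl)oxiran-2-yl]methanol | OC[C@@H]1O[C@H]1c1ccc(OCc2ccccc2)cc1
F2 | step 9 | (2S,3R)-3-{3,5-bis(benzyloxy)-2-[4-(benzyloxy)benzyl]phenoxy}-3-[4-(benzyloxy)phenyl]propane-1,2-diol | OC[C@H](O)[C@H](Oc1cc(OCc2ccccc2)cc(OCc2ccccc2)c1Cc1ccc(OCc2ccccc2)cc1)c1ccc(OCc2ccccc2)cc1
F3 | step 11 | 1-{4,6-bis(benzyloxy)-3-[4-(benzyloxy)benzyl]-2-hydroxyphenyl}ethan-1-one | CC(=O)c1c(O)c(Cc2ccc(OCc3ccccc3)cc2)c(OCc2ccccc2)cc1OCc1ccccc1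
F4 | step 11 | 1-{4,6-bis(benzyloxy)-3-[4-(benzyloxy)benzyl]-2-(methoxymethoxy)phenyl}ethan-1-one | CC(=O)c1c(OCOC)c(Cc2ccc(OCc3ccccc3)cc2)c(OCc2ccccc2)cc1OCc1ccccc1
F5 | step 11 | (E)-1-{4,6-bis(benzyloxy)-3-[4-(benzyloxy)benzyl]-2-(methoxymethoxy)phenyl}-3-[4-(benzyloxy)phenyl]prop-2-en-1-one | O=C(/C=C/c1ccc(OCc2ccccc2)cc1)c1c(OCOC)c(Cc2ccc(OCc3ccccc3)cc2)c(OCc2ccccc2)cc1OCc1ccccc1
F6 | step 11 | {4,6-bis(benzyloxy)-3-[4-(benzyloxy)benzyl]-2-(methoxymethoxy)phenyl}{(2R,3S)-3-[4-(benzyloxy)phenyl]oxiran-2-yl}methanone | O=C([C@@H]1O[C@H]1c1ccc(OCc2ccccc2)cc1)c1c(OCOC)c(Cc2ccc(OCc3ccccc3)cc2)c(OCc2ccccc2)cc1OCc1ccccc1
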